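Drimane numbering is used: C1 ester carbinol, C2, C3, C4 (CMe2), C5/C10 ring fusion, C6 free carbinol, C7=C8, C9. C11 is the CHO on C9 and C12 the CHO on C8. Ring A is C1–C5 plus C10, ring B is C5–C10, and β is the face of the C10 methyl.
**Retrosynthesis:** unmask C11 from its acetal, remove 6-OH (vinylogous Rubottom), return C12 to CH3, and remove the ester and the C1–H. This gives a racemic 1-oxodrim-7-ene, which is cut at C2–C3, C4–C5 and C9–C10 into isobutene and an acyclic α-xanthyl dienone. The dienone is cut at C5=C10 (cross metathesis), C6–C7 (sulfone alkylation) and C8=C9 (Wittig).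
**Enabling feature:** in ring A the unit C3–C4(CH3)2 is isobutene. It sits between C2 (α to the C1 oxygen, so an electrophilic α-keto radical) and C5 (β-carbon of the enone C1(=O)–C10=C5). The polarity alternates on through C10 (α-keto radical) and C9=C8, so one radical chain can close ring A and then ring B.
**Helpers:** C1 is carried as a ketone, C2 bears a xanthate (radical source), and C7 bears an ethylsulfonyl group. The sulfone first serves as the handle for the C6–C7 bond and then as the radical leaving group that fixes C7=C8. Both sulfur groups leave in the key step itself.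
**Stereochemistry:** the trans C5/C10 fusion and 9β come from chair–chair closure of ring B on the E-C8=C9 alkene. Absolute configuration and C1 come from a CBS reduction run as a kinetic resolution. C6 comes from α-face oxidation, since the axial methyls on C4 and C10 shield the β face.

Key step: step 9

Remark: the compounds marked as starting materials in the list are taken as commercial. The bicyclic ketone from the key step is racemic, and its SMILES shows the enantiomer that is carried on.

Step 1
Reactants: 1 2,2-dimethoxyacetaldehyde; 2 2-(triphenylphosphoranylidene)propanal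
Product: 3 (E)-4,4-dimethoxy-2-methylbut-2-enal
Conditions: toluene, 80 °C, slight excess of 1
Reagents that add atoms: none
Why: Wittig olefination with a formyl-stabilised ylide should give the E-enal (C7 and C11 trans across C8=C9), and the more electrophilic α,α-dialkoxy aldehyde 1 outcompetes product 3 for the ylide.

Step 2
Reactants: 3 (E)-4,4-dimethoxy-2-methylbut-2-enal
Product: 4 (E)-4,4-dimethoxy-2-methylbut-2-en-1-ol
Conditions: NaBH4, MeOH, 0 °C
Reagents that add atoms: none
Why: 1,2-reduction of the enal by borohydride leaves the acetal and the alkene geometry untouched.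

Step 3
Reactants: 4 (E)-4,4-dimethoxy-2-methylbut-2-en-1-ol
Product: 6 (E)-4-(ethylsulfonyl)-1,1-dimethoxy-3-methylbut-2-ene, via allylic mesylate 5 (not isolated)
Conditions: MsCl, Et3N, CH2Cl2, −20 °C; then EtSO2Na, DMF, 25 °C
Reagents that add atoms: methanesulfonyl chloride CS(=O)(=O)Cl (atoms in 5 only); sodium ethanesulfinate CCS(=O)[O-].[Na+]
Why: mesylation followed by SN2 S-alkylation of the soft sulfinate at the primary allylic carbon should give the allyl sulfone without allylic shift, and the acid-free medium spares the acetal.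

Step 4
Reactants: 6 (E)-4-(ethylsulfonyl)-1,1-dimethoxy-3-methylbut-2-ene; 7 allyl bromide
Product: 9 (±)-(E)-4-(ethylsulfonyl)-1,1-dimethoxy-3-methylhepta-2,6-diene, via lithiated sulfone 8 (not isolated)
Conditions: n-BuLi, THF, −78 °C; then 7, −78 °C
Reagents that add atoms: n-butyllithium [Li]CCCC (lithium in 8 only)
Why: α-alkylation of a lithiated allyl sulfone forms C6–C7; at −78 °C the anion should react next to sulfur, keep its E geometry and not expel methoxide, and the racemic stereocentre at C7 is destroyed in step 9.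

Step 5
Reactants: 10 methacryloyl chloride
Product: 11 N-methoxy-N,2-dimethylprop-2-enamide
Conditions: MeNHOMe·HCl, Et3N (2.2 equiv), CH2Cl2, 0 °C
Reagents that add atoms: N,O-dimethylhydroxylamine hydrochloride CNOC.Cl
Why: simple N-acylation gives the Weinreb amide.

Step 6
Reactants: 11 N-methoxy-N,2-dimethylprop-2-enamide
Product: 13 1-chloro-3-methylbut-3-en-2-one, via lithium hemiaminal adduct 12 (not isolated)
Conditions: ClCH2I, MeLi·LiBr, THF/Et2O, −78 °C; sat. NH4Cl; used as a cold solution
Reagents that add atoms: chloroiodomethane ClCI; methyllithium [Li]C (lithium in 12 only)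
Why: chloromethyllithium from iodine–lithium exchange adds 1,2 to the Weinreb amide and the chelated adduct holds until the quench, so neither over-addition nor conjugate addition should occur (a known route to α,β-unsaturated α'-chloroketones).

Step 7
Reactants: 9 (±)-(E)-4-(ethylsulfonyl)-1,1-dimethoxy-3-methylhepta-2,6-diene; 13 1-chloro-3-methylbut-3-en-2-one
Product: 14 (±)-(3E,7E)-1-chloro-6-(ethylsulfonyl)-9,9-dimethoxy-3,7-dimethylnona-3,7-dien-2-one
Conditions: 13 (3 equiv), second-generation Hoveyda–Grubbs catalyst (5 mol %), CH2Cl2, 40 °C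
Reagents that add atoms: none
Why: cross metathesis of a terminal alkene and a 1,1-disubstituted electron-poor alkene, a pairing known from methacrolein and methacrylates, should give the E-trisubstituted enone (C5=C10) while the hindered C8=C9 alkene stays out; the neutral medium suits the acidic, base-labile sulfone.

Step 8
Reactants: 14 (±)-(3E,7E)-1-chloro-6-(ethylsulfonyl)-9,9-dimethoxy-3,7-dimethylnona-3,7-dien-2-one
Product: 15 (±)-S-[(3E,7E)-6-(ethylsulfonyl)-9,9-dimethoxy-3,7-dimethyl-2-oxonona-3,7-dien-1-yl] O-ethyl dithiocarbonate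
Conditions: EtOCS2K, acetone, 0 °C
Reagents that add atoms: potassium O-ethyl dithiocarbonate CCOC(=S)[S-].[K+]
Why: SN2 displacement of the activated α-chloride by the soft, weakly basic xanthate salt does not touch the vinylogously acidic C6 hydrogens.

Step 9
Reactants: 15 (±)-S-[(3E,7E)-6-(ethylsulfonyl)-9,9-dimethoxy-3,7-dimethyl-2-oxonona-3,7-dien-1-yl] O-ethyl dithiocarbonate; 16 isobutene
Product: 18 (±)-11,11-dimethoxydrim-7-en-1-one (5α-H; 9β-dimethoxymethyl; 10β-methyl), via tertiary xanthate adduct 17 (not isolated)
Conditions: 16 (20 equiv), dilauroyl peroxide (0.4 equiv, pumped in over 8 h), NaHCO3, ClCH2CH2Cl (0.1 M), pressure vessel, 85 °C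
Reagents that add atoms: none
Why: Proposed new method: peroxide-initiated xanthate transfer frees the electrophilic C2 α-keto radical, which has no ring closure open to it and so adds to the CH2 end of electron-rich isobutene (C2–C3); the nucleophilic tertiary C4 radical, stored reversibly as 17, then closes ring A by 6-endo-trig attack on C5, the β-carbon of the enone (C4–C5), the 5-exo mode being anti-Michael and blocked by the C10 methyl. The electrophilic tertiary C10 α-keto radical closes ring B by 6-endo-trig attack on C9 of the allyl sulfone, β-scission of the C7–S bond fixes C7=C8, and the ethylsulfonyl radical loses SO2 to an ethyl radical that attacks the C=S group of 15 and carries the chain. Closest known reaction types are xanthate-transfer addition–cyclisation cascades, radical bicyclisation of geranyl-type chains to trans-decalins and radical allylation by allyl ethyl sulfones; new is that an intermolecular alkene insertion opens the bicyclisation. C5 is formed without bias (racemate), and C10 is set relative to it because ring B closes through a chair on the ring A chair, with the side chain on C5 equatorial and the new C9–C10 bond equatorial, which leaves the smaller methyl group axial next to the axial C4 methyl and gives the trans fusion. C9 is set by the E geometry of C8=C9, which holds C11 anti to C7 and so equatorial (β) in that chair. The step needs capture of the C2 radical by isobutene only (large excess of 16, the alkenes of 15 being trisubstituted and hindered), cyclisation of the C4 radical faster than its loss (polarity match and reversible xanthate storage) and a single alkene position (the sulfone).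

Step 10
Reactants: 18 (±)-11,11-dimethoxydrim-7-en-1-one
Product: 19 11,11-dimethoxydrim-7-en-1β-ol (1R; single enantiomer)
Conditions: (S)-2-methyl-CBS-oxazaborolidine (0.15 equiv), BH3·SMe2 (0.3 equiv), THF, −10 °C, run to about half conversion; MeOH, then aqueous work-up; chromatography removes the unreacted enantiomeric ketone
Reagents that add atoms: none
Why: CBS reduction is used as a kinetic resolution: the catalyst binds the carbonyl group with quaternary C10 as the large and C2 as the small flank, and its preferred hydride delivery coincides with the open α face (axial attack, away from the C10 methyl and C11) only in the enantiomer drawn, which should give the equatorial 1β (R) alcohol while the mismatched enantiomer lags behind.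

Step 11
Reactants: 19 11,11-dimethoxydrim-7-en-1β-ol; 20 (E)-4-methoxycinnamoyl chloride
Product: 21 11,11-dimethoxydrim-7-en-1β-yl (E)-4-methoxycinnamate
Conditions: 20, DMAP, Et3N, CH2Cl2, 0 → 40 °C
Reagents that add atoms: none
Why: DMAP-catalysed acylation of the equatorial, neopentyl-type alcohol by the acid chloride meets no competing nucleophile.

Step 12
Reactants: 21 11,11-dimethoxydrim-7-en-1β-yl (E)-4-methoxycinnamate
Product: 23 11,11-dimethoxy-12-oxodrim-7-en-1β-yl (E)-4-methoxycinnamate, via allylic alcohol 22 (not isolated)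
Conditions: SeO2 (0.5 equiv), t-BuOOH, CH2Cl2, 0 → 25 °C; filtration; then MnO2, CH2Cl2, 25 °C
Reagents that add atoms: selenium dioxide O=[Se]=O; tert-butyl hydroperoxide CC(C)(C)OO
Why: SeO2 allylic oxidation (ene reaction, then [2,3]-shift) acts at the more substituted end of C7=C8, where the C12 methyl is far more accessible than the tertiary C9–H, and MnO2 takes the primary allylic alcohol to the enal in a near-neutral medium that spares the acetal.

Step 13
Reactants: 23 11,11-dimethoxy-12-oxodrim-7-en-1β-yl (E)-4-methoxycinnamate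
Product: 24 12-(tert-butyldimethylsilyloxy)-11,11-dimethoxydrima-6,8(12)-dien-1β-yl (E)-4-methoxycinnamate
Conditions: TBSOTf (1.1 equiv), Et3N (3 equiv), CH2Cl2, −78 → −30 °C
Reagents that add atoms: tert-butyldimethylsilyl triflate CC(C)(C)[Si](C)(C)OS(=O)(=O)C(F)(F)F
Why: in this soft enolisation, O-silylation of the enal makes the γ-hydrogens on C6 (the only position conjugated to the carbonyl group) acidic enough for Et3N, and low temperature with about one equivalent of triflate is meant to spare the hindered acetal.

Step 14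
Reactants: 24 12-(tert-butyldimethylsilyloxy)-11,11-dimethoxydrima-6,8(12)-dien-1β-yl (E)-4-methoxycinnamate
Product: 26 6α-hydroxy-11,11-dimethoxy-12-oxodrim-7-en-1β-yl (E)-4-methoxycinnamate, via epoxy silyl enol ether 25 (not isolated)
Conditions: dimethyldioxirane (1.0 equiv), acetone/CH2Cl2, −78 → −30 °C; then Bu4NF/AcOH (1:1), THF, 0 °C
Reagents that add atoms: dimethyldioxirane CC1(C)OO1
Why: in this vinylogous Rubottom oxidation, as in the peracid oxidation of steroidal 3,5-dienol ethers at C6, the oxidant should take the distal C6=C7 bond from the α face (the axial methyls on C4 and C10 cover the β face), and fluoride-triggered opening of the allylic C7–O bond keeps the C6–O bond, giving the equatorial 6α-hydroxyl and restoring C7=C8–CHO.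

Step 15
Reactants: 26 6α-hydroxy-11,11-dimethoxy-12-oxodrim-7-en-1β-yl (E)-4-methoxycinnamate
Product: 27 target, (1R,4aS,5S,8R,8aS)-7,8-diformyl-5-hydroxy-4,4,8a-trimethyl-1,2,3,4,4a,5,8,8a-octahydronaphthalen-1-yl (E)-3-(4-methoxyphenyl)prop-2-enoate
Conditions: PPTS (0.2 equiv), acetone/H2O 9:1, 25 °C
Reagents that add atoms: water O
Why: mild acid hydrolysis of the dimethyl acetal frees the C11 aldehyde under conditions too weak to enolise C9, cleave the ester or ionise the allylic alcohol, so the 9β-formyl group should be kept.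

Compound list
1 | 2,2-dimethoxyacetaldehyde | COC(OC)C=O | starting material
2 | 2-(triphenylphosphoranylidene)propanal | CC(C=O)=P(c1ccccc1)(c1ccccc1)c1ccccc1 | starting material
3 | (E)-4,4-dimethoxy-2-methylbut-2-enal | O=C/C(C)=C/C(OC)OC | intermediate
4 | (E)-4,4-dimethoxy-2-methylbut-2-en-1-ol | OC/C(C)=C/C(OC)OC | intermediate
5 | (E)-4,4-dimethoxy-2-methylbut-2-enyl methanesulfonate (not isolated) | CS(=O)(=O)OC/C(C)=C/C(OC)OC | intermediate
6 | (E)-4-(ethylsulfonyl)-1,1-dimethoxy-3-methylbut-2-ene | CCS(=O)(=O)C/C(C)=C/C(OC)OC | intermediate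
7 | allyl bromide | C=CCBr | starting material
8 | α-lithiated sulfone of 6 (not isolated) | [Li]C(S(=O)(=O)CC)/C(C)=C/C(OC)OC | intermediate
9 | (±)-(E)-4-(ethylsulfonyl)-1,1-dimethoxy-3-methylhepta-2,6-diene | C=CCC(S(=O)(=O)CC)/C(C)=C/C(OC)OC | intermediate
10 | methacryloyl chloride | C=C(C)C(=O)Cl | starting material
11 | N-methoxy-N,2-dimethylprop-2-enamide | C=C(C)C(=O)N(C)OC | intermediate
12 | lithium hemiaminal adduct of 11 and chloromethyllithium (not isolated) | C=C(C)C([O-])(CCl)N(C)OC.[Li+] | intermediate
13 | 1-chloro-3-methylbut-3-en-2-one | C=C(C)C(=O)CCl | intermediate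
14 | (±)-(3E,7E)-1-chloro-6-(ethylsulfonyl)-9,9-dimethoxy-3,7-dimethylnona-3,7-dien-2-one | ClCC(=O)/C(C)=C/CC(S(=O)(=O)CC)/C(C)=C/C(OC)OC | intermediate
15 | (±)-S-[(3E,7E)-6-(ethylsulfonyl)-9,9-dimethoxy-3,7-dimethyl-2-oxonona-3,7-dien-1-yl] O-ethyl dithiocarbonate | CCOC(=S)SCC(=O)/C(C)=C/CC(S(=O)(=O)CC)/C(C)=C/C(OC)OC | intermediate
16 | isobutene (2-methylpropene) | CC(C)=C | starting material
17 | (±)-S-[(6E,10E)-9-(ethylsulfonyl)-12,12-dimethoxy-2,6,10-trimethyl-5-oxododeca-6,10-dien-2-yl] O-ethyl dithiocarbonate (not isolated) | CCOC(=S)SC(C)(C)CCC(=O)/C(C)=C/CC(S(=O)(=O)CC)/C(C)=C/C(OC)OC | intermediate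
18 | (±)-11,11-dimethoxydrim-7-en-1-one, 5α-H, 9β-CH(OMe)2, 10β-CH3 (racemate; enantiomer carried on is drawn) | O=C1CCC(C)(C)[C@@H]2CC=C(C)[C@H](C(OC)OC)[C@@]12C | intermediate
19 | 11,11-dimethoxydrim-7-en-1β-ol (1R) | O[C@@H]1CCC(C)(C)[C@@H]2CC=C(C)[C@H](C(OC)OC)[C@@]12C | intermediate
20 | (E)-4-methoxycinnamoyl chloride | COc1ccc(/C=C/C(=O)Cl)cc1 | starting material
21 | 11,11-dimethoxydrim-7-en-1β-yl (E)-4-methoxycinnamate | COc1ccc(/C=C/C(=O)O[C@@H]2CCC(C)(C)[C@@H]3CC=C(C)[C@H](C(OC)OC)[C@@]23C)cc1 | intermediate
22 | 12-hydroxy-11,11-dimethoxydrim-7-en-1β-yl (E)-4-methoxycinnamate (not isolated) | COc1ccc(/C=C/C(=O)O[C@@H]2CCC(C)(C)[C@@H]3CC=C(CO)[C@H](C(OC)OC)[C@@]23C)cc1 | intermediate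
23 | 11,11-dimethoxy-12-oxodrim-7-en-1β-yl (E)-4-methoxycinnamate | COc1ccc(/C=C/C(=O)O[C@@H]2CCC(C)(C)[C@@H]3CC=C(C=O)[C@H](C(OC)OC)[C@@]23C)cc1 | intermediate
24 | 12-(tert-butyldimethylsilyloxy)-11,11-dimethoxydrima-6,8(12)-dien-1β-yl (E)-4-methoxycinnamate (C8=C12 geometry not fixed, of no consequence) | COc1ccc(/C=C/C(=O)O[C@@H]2CCC(C)(C)[C@@H]3C=CC(=CO[Si](C)(C)C(C)(C)C)[C@H](C(OC)OC)[C@@]23C)cc1 | intermediate
25 | 6α,7α-epoxide of 24 (not isolated) | COc1ccc(/C=C/C(=O)O[C@@H]2CCC(C)(C)[C@@H]3[C@H]4O[C@H]4C(=CO[Si](C)(C)C(C)(C)C)[C@H](C(OC)OC)[C@@]23C)cc1 | intermediate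
26 | 6α-hydroxy-11,11-dimethoxy-12-oxodrim-7-en-1β-yl (E)-4-methoxycinnamate | COc1ccc(/C=C/C(=O)O[C@@H]2CCC(C)(C)[C@@H]3[C@@H](O)C=C(C=O)[C@H](C(OC)OC)[C@@]23C)cc1 | intermediate
27 | 1β-[(E)-4-methoxycinnamoyloxy]-6α-hydroxydrim-7-ene-11,12-dial | COc1ccc(/C=C/C(=O)O[C@@H]2CCC(C)(C)[C@@H]3[C@@H](O)C=C(C=O)[C@H](C=O)[C@@]23C)cc1 | target

Total steps: 15. Longest linear sequence: 13 (steps 1–4 and 7–15).

Steps most likely to fail

**1. Step 9.**
- What may go wrong: thermal elimination of the tertiary xanthate, or chain growth with isobutene, before ring A closes.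
- The C10 radical may be intercepted by xanthate transfer or hydrogen abstraction before the hindered C9–C10 bond forms.
- Ring B may close through a boat, which erodes the fusion or the C9 selectivity.
- Fallback (known chemistry, bonds made one after another), from 15 back to 18. Radical allylation of 15 by ethyl 2-methylallyl sulfone (dilauroyl peroxide, ClCH2CH2Cl, reflux) forms C2–C3 alone. It gives the homomethallyl ketone (±)-(6E,10E)-9-(ethylsulfonyl)-12,12-dimethoxy-2,6,10-trimethyldodeca-1,6,10-trien-5-one F1.
- Hydrogen-atom-transfer initiation at its 1,1-disubstituted alkene (Fe(acac)3, PhSiH3, EtOH, 60 °C) follows reductive olefin–enone coupling and hydrogen-atom-transfer-initiated polyene bicyclisation. It generates the same C4 radical with no xanthate or isobutene present, and the same two closures and loss of the sulfonyl group lead back to 18.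

**2. Step 13 (together with step 14).**
- What may go wrong: the silyl triflate may ionise the acetal, with elimination to an enol ether.
- Removal of the C6 hydrogen, which lies under the two axial methyl groups, may be slow.
- The later oxidation may occur at C8 instead of C6.
- Fallback without any enolisation, from 21 back to 26. Allylic oxidation at C6 (CrO3, 3,5-dimethylpyrazole, CH2Cl2, −20 °C) gives 11,11-dimethoxy-6-oxodrim-7-en-1β-yl (E)-4-methoxycinnamate F2.
- Luche reduction (NaBH4, CeCl3·7H2O, MeOH), with hydride from the open α face, gives the axial 6β-alcohol F3.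
- Anti elimination of the 6β-oxygen and H-5α (SOCl2, pyridine, 0 °C) gives the homoannular drima-5,7-diene F4.
- Hydroboration–oxidation (BH3·THF, 0 °C; NaBO3) adds hydrogen to C5 and boron to C6 from the α face on steroidal 5,7-dienes. Here it should give the 5α-H, 6α-hydroxydrim-7-ene F5.
- SeO2/t-BuOOH gives the 6α,12-diol F6, and TEMPO/PhI(OAc)2 oxidises only its primary alcohol, which returns to 26.

**3. Step 10.**
- What may go wrong: too small a rate difference between the enantiomers, or uncatalysed borane reduction of the mismatched ketone from its own α face. Either lowers the enantiomeric purity of the alcohol.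
- Fallback by classical resolution, from 18 back to 19. NaBH4 (MeOH, 0 °C) reduces both enantiomers from the α face to the racemic 1β-alcohol F7.
- Esterification with (S)-O-methylmandelic acid (DCC, DMAP, CH2Cl2) gives two diastereomeric esters. The ester of the (1R) alcohol, F8, is separated by chromatography or crystallisation.
- LiAlH4 (Et2O, 0 °C) cleaves F8 to 19.

Further compounds
F1 | step 9 | (±)-(6E,10E)-9-(ethylsulfonyl)-12,12-dimethoxy-2,6,10-trimethyldodeca-1,6,10-trien-5-one | C=C(C)CCC(=O)/C(C)=C/CC(S(=O)(=O)CC)/C(C)=C/C(OC)OC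
F2 | step 13 | 11,11-dimethoxy-6-oxodrim-7-en-1β-yl (E)-4-methoxycinnamate | COc1ccc(/C=C/C(=O)O[C@@H]2CCC(C)(C)[C@@H]3C(=O)C=C(C)[C@H](C(OC)OC)[C@@]23C)cc1
F3 | step 13 | 6β-hydroxy-11,11-dimethoxydrim-7-en-1β-yl (E)-4-methoxycinnamate | COc1ccc(/C=C/C(=O)O[C@@H]2CCC(C)(C)[C@@H]3[C@H](O)C=C(C)[C@H](C(OC)OC)[C@@]23C)cc1
F4 | step 13 | 11,11-dimethoxydrima-5,7-dien-1β-yl (E)-4-methoxycinnamate | COc1ccc(/C=C/C(=O)O[C@@H]2CCC(C)(C)C3=CC=C(C)[C@H](C(OC)OC)[C@@]23C)cc1
F5 | step 13 | 6α-hydroxy-11,11-dimethoxydrim-7-en-1β-yl (E)-4-methoxycinnamate | COc1ccc(/C=C/C(=O)O[C@@H]2CCC(C)(C)[C@@H]3[C@@H](O)C=C(C)[C@H](C(OC)OC)[C@@]23C)cc1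
F6 | step 13 | 6α,12-dihydroxy-11,11-dimethoxydrim-7-en-1β-yl (E)-4-methoxycinnamate | COc1ccc(/C=C/C(=O)O[C@@H]2CCC(C)(C)[C@@H]3[C@@H](O)C=C(CO)[C@H](C(OC)OC)[C@@]23C)cc1
F7 | step 10 | (±)-11,11-dimethoxydrim-7-en-1β-ol (racemate, one enantiomer drawn) | O[C@@H]1CCC(C)(C)[C@@H]2CC=C(C)[C@H](C(OC)OC)[C@@]12C
F8 | step 10 | (1R)-11,11-dimethoxydrim-7-en-1β-yl (S)-2-methoxy-2-phenylacetate | CO[C@H](C(=O)O[C@@H]1CCC(C)(C)[C@@H]2CC=C(C)[C@H](C(OC)OC)[C@@]12C)c1ccccc1
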